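A direct plan would buy ring A as 3,4,5-trimethoxyphenol and raise it in four steps (methylation, lithiation–borylation–oxidation, methylation, lithiation–formylation) to pentamethoxybenzaldehyde A1.
A1 would be joined with a ring B arylacetylide and oxidised to ynone A2, and iodine monochloride would close ring C at O1–C2 to 3-iodoflavone A3. Iodine–magnesium exchange, borylation and oxidation would then give flavonol ether A4, and BCl3 would finally free the 5- and 3'-hydroxyls.
Weak point 1, the linear build-up of A1: four steps that form no bond of the flavone skeleton and put two methyl groups on ring A that are cut off again later.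
Weak point 2, the oxidation of C3 after ring closure: an organomagnesium next to the C4 carbonyl and a boron-to-oxygen shift are spent on an oxygen that the ring-forming step could have carried.
Weak point 3, the final BCl3 cleavage: it must pick the 5-methyl ether out of six methyl ethers and remove a benzyl group at the same time, on the most valuable intermediate.

**Retrosynthetic overview**
Ring A (C4a, C5, C6, C7, C8, C8a) bears oxygen on five of its six carbons, with the vicinal methoxyls at C6/C7 flanked by the para-related C5–OH and C8–OMe: the imprint of dimethyl squarate plus one methylating agent.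
Ring A would therefore be built last, from non-aromatic carbon: C8–C8a by 1,2-addition of the C6-lithiated 4-pyranone 14 to squarate 13, and C4a–C5 by thermal ring expansion of the 4-pyranonyl-4-methoxycyclobutenone 16.
Ring C would be formed first, as monocyclic 2-aryl-3-(benzyloxy)-4-pyranone 12, from ring B acid chloride 4 and β-ethoxy enone 9 (C2–C3 by Claisen acylation, O1–C8a by addition–elimination).
The C5 hydroxyl would arise free from the ketene carbonyl, the C3 oxygen would come in with 9 as a benzyl ether, and both benzyl groups would leave by hydrogenolysis: no pentamethoxyarene, no late C3 oxidation, no selective demethylation.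

Key step: step 6

Remark: the Z geometry of the enol ether in 6 to 11 is written for definiteness; it is erased in step 4 and has no bearing on the outcome.

**Route**

Step 1
Reactants: 1 3-hydroxy-4,5-dimethoxybenzoic acid
Product: 3 3-(benzyloxy)-4,5-dimethoxybenzoic acid, via dibenzylated ester 2 (not isolated)
Conditions: BnBr (2.3 equiv), K2CO3, DMF, 60 °C; then NaOH, MeOH/H2O, 60 °C; aq. HCl
Reagents that add atoms: benzyl bromide, BrCc1ccccc1; sodium hydroxide, [Na+].[OH-]
Why: Williamson O-benzylation of phenoxide and carboxylate followed by saponification of the benzyl ester should leave only the future 3'-hydroxyl masked, as an ether that tolerates lithium amides, acid chlorides and heat and is removed at the end without a Lewis acid.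

Step 2
Reactants: 3 3-(benzyloxy)-4,5-dimethoxybenzoic acid
Product: 4 3-(benzyloxy)-4,5-dimethoxybenzoyl chloride
Conditions: (COCl)2, DMF (cat.), CH2Cl2, 0 °C to rt
Reagents that add atoms: oxalyl chloride, O=C(Cl)C(Cl)=O
Why: Acid chloride formation through the Vilsmeier-type chloroiminium catalyst is mild enough for the aryl benzyl ether and gives the acylating agent for step 4 after simple evaporation.

Step 3
Reactants: 5 2-(benzyloxy)-N-methoxy-N-methylacetamide; 6 (Z)-1-bromo-2-ethoxyethene
Product: 9 (3Z)-1-(benzyloxy)-4-ethoxybut-3-en-2-one, via (Z)-2-ethoxyvinyllithium 7 (not isolated), via lithium hemiaminal alkoxide 8 (not isolated)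
Conditions: 6, t-BuLi (2 equiv), THF, −78 °C; then 5, −78 to 0 °C; aq. NH4Cl
Reagents that add atoms: none
Why: Bromine–lithium exchange with retention of alkene geometry and Weinreb ketone synthesis, in which the chelated tetrahedral adduct 8 prevents a second addition, should give the β-ethoxy enone that carries C3 with its benzyl-protected oxygen, C4, C4a and C8a of the target.

Step 4
Reactants: 9 (3Z)-1-(benzyloxy)-4-ethoxybut-3-en-2-one; 4 3-(benzyloxy)-4,5-dimethoxybenzoyl chloride
Product: 12 3-(benzyloxy)-2-[3-(benzyloxy)-4,5-dimethoxyphenyl]-4H-pyran-4-one, via lithium dienolate 10 (not isolated), via open-chain 1,3-diketone 11 (not isolated)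
Conditions: 9 (2 equiv), LiN(SiMe3)2 (2 equiv), THF, −78 °C; 4 (1 equiv), −78 °C; then TFA, CH2Cl2, rt
Reagents that add atoms: none
Why: Claisen-type C-acylation of the lithium enolate by the aroyl chloride (the second equivalent of enolate takes up the acidic diketone proton), then acid-induced 6-endo addition of the aryl ketone enol oxygen to the β-ethoxy enone with loss of ethanol, is the established γ-pyrone synthesis from β-alkoxy enone enolates and acid chlorides.

Step 5
Reactants: 12 3-(benzyloxy)-2-[3-(benzyloxy)-4,5-dimethoxyphenyl]-4H-pyran-4-one; 13 dimethyl squarate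
Product: 16 3-(benzyloxy)-2-[3-(benzyloxy)-4,5-dimethoxyphenyl]-6-(1,2,3-trimethoxy-4-oxocyclobut-2-en-1-yl)-4H-pyran-4-one (racemic), via C6-lithiated pyranone 14 (not isolated), via lithium cyclobutenyl alkoxide 15 (not isolated)
Conditions: lithium 2,2,6,6-tetramethylpiperidide (1.1 equiv, from the amine and n-BuLi), THF, −78 °C; cannulated into 13 (1.2 equiv), THF, −78 °C; MeOTf (1.2 equiv), −78 to 0 °C
Reagents that add atoms: methyl trifluoromethanesulfonate, COS(=O)(=O)C(F)(F)F
Why: Deprotonative lithiation at C6, the only ring hydrogen alpha to the ring oxygen (the position corresponding to C2 of chromones, which hindered lithium amides metalate), then 1,2-addition of the vinyllithium to one squarate carbonyl and O-methylation of the tertiary lithium alkoxide in the same flask should give 16; its carbinol stereocentre forms as a racemate and is erased in step 6.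

Step 6
Reactants: 16 3-(benzyloxy)-2-[3-(benzyloxy)-4,5-dimethoxyphenyl]-6-(1,2,3-trimethoxy-4-oxocyclobut-2-en-1-yl)-4H-pyran-4-one
Product: 19 3-(benzyloxy)-2-[3-(benzyloxy)-4,5-dimethoxyphenyl]-5-hydroxy-6,7,8-trimethoxy-4H-chromen-4-one, via dienylketene 17 (not isolated), via 4aH-chromene-4,5-dione tautomer 18 (not isolated)
Conditions: toluene (degassed, 0.02 M), 110 °C
Reagents that add atoms: none
Why: Heating opens the cyclobutenone of 16 by conrotatory 4π cleavage of the C1–C4 bond with the C4 methoxy group turning outward, so that the pyranonyl group lies cis to the ketene in dienylketene 17; 6π electrocyclisation of 17 across the pyranone C5=C6 bond forms the C4a–C5 bond of the flavone, and tautomerisation of dienone 18 gives the phenol of ring A. The closest known reaction type is the thermal ring expansion of 4-aryl-, 4-heteroaryl- and 4-alkenyl-4-alkoxycyclobutenones derived from squarates to highly oxygenated phenols (Moore rearrangement). Ring A closes as a six-membered carbocycle by disrotatory 6π closure at a carbon–carbon bond, onto a ring C that is already in place. No stereocentre is created, and the carbinol stereocentre of 16 is erased. The step needs the alkenyl partner to turn inward on ring opening, closure at carbon without trapping of the ketene, and a single site of closure: the first is secured by the outward preference of the oxygen donor at C4, the second by the methylated carbinol oxygen (no hydroxyl that could give a butenolide), by high dilution and by the match of the electrophilic ketene carbon with pyranone C5, the β-carbon of the O1–C6=C5 enol ether, and the third by C5 being the only ring position next to the point of attachment. In this one operation C5 emerges as the free, chelated hydroxyl while C6, C7 and C8 carry their methoxyls, which is the full substitution of ring A.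

Step 7
Reactants: 19 3-(benzyloxy)-2-[3-(benzyloxy)-4,5-dimethoxyphenyl]-5-hydroxy-6,7,8-trimethoxy-4H-chromen-4-one
Product: 20 3-demethyldigicitrin, 3,5-dihydroxy-2-(3-hydroxy-4,5-dimethoxyphenyl)-6,7,8-trimethoxy-4H-chromen-4-one
Conditions: H2 (1 atm), 10% Pd/C, EtOAc/MeOH, rt
Reagents that add atoms: none
Why: Catalytic hydrogenolysis should cleave the aryl benzyl ether and the C3 enol benzyl ether together while the five methyl ethers and the tetrasubstituted, conjugated C2=C3 bond of the chromone remain untouched.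

**Compound list**

1 | 3-hydroxy-4,5-dimethoxybenzoic acid | COc1cc(C(=O)O)cc(O)c1OC | starting material
2 | benzyl 3-(benzyloxy)-4,5-dimethoxybenzoate | COc1cc(C(=O)OCc2ccccc2)cc(OCc2ccccc2)c1OC | intermediate
3 | 3-(benzyloxy)-4,5-dimethoxybenzoic acid | COc1cc(C(=O)O)cc(OCc2ccccc2)c1OC | intermediate
4 | 3-(benzyloxy)-4,5-dimethoxybenzoyl chloride | COc1cc(C(=O)Cl)cc(OCc2ccccc2)c1OC | intermediate
5 | 2-(benzyloxy)-N-methoxy-N-methylacetamide | CON(C)C(=O)COCc1ccccc1 | starting material
6 | (Z)-1-bromo-2-ethoxyethene | CCO/C=C\Br | starting material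
7 | (Z)-(2-ethoxyethenyl)lithium | CCO/C=C\[Li] | intermediate
8 | lithium (3Z)-1-(benzyloxy)-4-ethoxy-2-[methoxy(methyl)amino]but-3-en-2-olate (racemic) | CCO/C=C\C(O[Li])(COCc1ccccc1)N(C)OC | intermediate
9 | (3Z)-1-(benzyloxy)-4-ethoxybut-3-en-2-one | CCO/C=C\C(=O)COCc1ccccc1 | intermediate
10 | lithium (3Z)-1-(benzyloxy)-4-ethoxybuta-1,3-dien-2-olate | CCO/C=C\C(O[Li])=COCc1ccccc1 | intermediate
11 | (4Z)-2-(benzyloxy)-1-[3-(benzyloxy)-4,5-dimethoxyphenyl]-5-ethoxypent-4-ene-1,3-dione (racemic) | CCO/C=C\C(=O)C(OCc1ccccc1)C(=O)c1cc(OC)c(OC)c(OCc2ccccc2)c1 | intermediate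
12 | 3-(benzyloxy)-2-[3-(benzyloxy)-4,5-dimethoxyphenyl]-4H-pyran-4-one | COc1cc(-c2occc(=O)c2OCc2ccccc2)cc(OCc2ccccc2)c1OC | intermediate
13 | dimethyl squarate, 3,4-dimethoxycyclobut-3-ene-1,2-dione | COC1=C(OC)C(=O)C1=O | starting material
14 | {5-(benzyloxy)-6-[3-(benzyloxy)-4,5-dimethoxyphenyl]-4-oxo-4H-pyran-2-yl}lithium | COc1cc(-c2oc([Li])cc(=O)c2OCc2ccccc2)cc(OCc2ccccc2)c1OC | intermediate
15 | lithium 1-{5-(benzyloxy)-6-[3-(benzyloxy)-4,5-dimethoxyphenyl]-4-oxo-4H-pyran-2-yl}-2,3-dimethoxy-4-oxocyclobut-2-en-1-olate (racemic) | COC1=C(OC)C(O[Li])(c2cc(=O)c(OCc3ccccc3)c(-c3cc(OC)c(OC)c(OCc4ccccc4)c3)o2)C1=O | intermediate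
16 | 3-(benzyloxy)-2-[3-(benzyloxy)-4,5-dimethoxyphenyl]-6-(1,2,3-trimethoxy-4-oxocyclobut-2-en-1-yl)-4H-pyran-4-one (racemic) | COC1=C(OC)C(OC)(c2cc(=O)c(OCc3ccccc3)c(-c3cc(OC)c(OC)c(OCc4ccccc4)c3)o2)C1=O | intermediate
17 | 3-(benzyloxy)-2-[3-(benzyloxy)-4,5-dimethoxyphenyl]-6-[(1Z)-1,2,3-trimethoxy-4-oxobuta-1,3-dien-1-yl]-4H-pyran-4-one | O=C=C(OC)/C(OC)=C(/OC)c1cc(=O)c(OCc2ccccc2)c(-c2cc(OC)c(OC)c(OCc3ccccc3)c2)o1 | intermediate
18 | 3-(benzyloxy)-2-[3-(benzyloxy)-4,5-dimethoxyphenyl]-6,7,8-trimethoxy-4aH-chromene-4,5-dione (racemic) | COC1=C(OC)C(OC)=C2OC(c3cc(OC)c(OC)c(OCc4ccccc4)c3)=C(OCc3ccccc3)C(=O)C2C1=O | intermediate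
19 | 3-(benzyloxy)-2-[3-(benzyloxy)-4,5-dimethoxyphenyl]-5-hydroxy-6,7,8-trimethoxy-4H-chromen-4-one | COc1cc(-c2oc3c(OC)c(OC)c(OC)c(O)c3c(=O)c2OCc2ccccc2)cc(OCc2ccccc2)c1OC | intermediate
20 | 3-demethyldigicitrin, 3,5-dihydroxy-2-(3-hydroxy-4,5-dimethoxyphenyl)-6,7,8-trimethoxy-4H-chromen-4-one | COc1cc(-c2oc3c(OC)c(OC)c(OC)c(O)c3c(=O)c2O)cc(O)c1OC | target

**Step count and risk**

Total: 7 steps. Longest linear sequence: 6 steps (steps 1, 2, 4, 5, 6, 7 from 1); step 3 is a one-step branch.

Steps most likely to fail: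

Step 5. Metalation may take place at C5 next to the carbonyl, followed by ring opening of the pyranone, or the lithiated pyranone may decay before it meets the squarate; methyl triflate may also alkylate the pyranone carbonyl oxygen. The fallback turns the union round and replaces deprotonation by halogen–metal exchange. It sets out from 12:
- α-Iodination of the vinylogous ester with I2 and pyridine in CH2Cl2 (addition of pyridine at C6, iodination of the enolate, elimination; ring B is not attacked by this mechanism) should give 3-(benzyloxy)-2-[3-(benzyloxy)-4,5-dimethoxyphenyl]-5-iodo-4H-pyran-4-one F1.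
- Iodine–magnesium exchange with i-PrMgCl·LiCl in THF at −40 °C, as known for 3-iodochromones, would give the C5 Grignard reagent {5-(benzyloxy)-6-[3-(benzyloxy)-4,5-dimethoxyphenyl]-4-oxo-4H-pyran-3-yl}magnesium chloride F2.
- Addition of F2 to 13 and aqueous work-up would give the 5-(1-hydroxy-2,3-dimethoxy-4-oxocyclobut-2-en-1-yl)pyranone F3.
- Thermolysis of F3 in toluene under argon would close ring A at C8–C8a and give 3-(benzyloxy)-2-[3-(benzyloxy)-4,5-dimethoxyphenyl]-5,8-dihydroxy-6,7-dimethoxy-4H-chromen-4-one F4.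
- Selective methylation of the non-chelated 8-hydroxyl of F4 (MeI 1.05 equiv, K2CO3, acetone) would come back to the route at 19.

Step 6. The dienylketene may close too slowly onto the partly aromatic pyranone and be lost to dimerisation or to adventitious nucleophiles. The fallback builds ring A first on a simple vinyl ether and ring C afterwards by classical means. It sets out from 13 and 4:
- (1-Methoxyethenyl)lithium F5 (methyl vinyl ether, t-BuLi, THF) would add to 13, and methylation with MeOTf would give 2,3,4-trimethoxy-4-(1-methoxyethenyl)cyclobut-2-en-1-one F6.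
- Ring expansion of F6 in refluxing toluene, the alkenyl case with the closest precedent, would give 2,3,4,5-tetramethoxyphenol F7.
- Houben–Hoesch acylation of F7 at its only free position with (benzyloxy)acetonitrile (ZnCl2, HCl, Et2O) would give 2-(benzyloxy)-1-(2-hydroxy-3,4,5,6-tetramethoxyphenyl)ethan-1-iminium chloride F8, hydrolysed with warm water to 2-(benzyloxy)-1-(2-hydroxy-3,4,5,6-tetramethoxyphenyl)ethan-1-one F9.
- O-Aroylation of F9 with 4 in pyridine would give 2-[(benzyloxy)acetyl]-3,4,5,6-tetramethoxyphenyl 3-(benzyloxy)-4,5-dimethoxybenzoate F10.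
- Baker–Venkataraman rearrangement of F10 (KOH, pyridine, 50 °C) would give 2-(benzyloxy)-1-[3-(benzyloxy)-4,5-dimethoxyphenyl]-3-(2-hydroxy-3,4,5,6-tetramethoxyphenyl)propane-1,3-dione F11.
- Cyclodehydration of F11 (AcOH, cat. H2SO4) would give 3-(benzyloxy)-2-[3-(benzyloxy)-4,5-dimethoxyphenyl]-5,6,7,8-tetramethoxy-4H-chromen-4-one F12.
- BCl3 with pentamethylbenzene in CH2Cl2 (−78 to 0 °C) would cleave the chelated 5-methyl ether and both benzyl ethers of F12, so this fallback comes back to the route at 20 and accepts the selective demethylation that the main route avoids.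

Step 4. The α-alkoxy dienolate may be acylated on oxygen in place of carbon, or the β-ethoxy enone may be hydrolysed before the ring closes. The fallback replaces the acylation by a cyclocondensation with an aldehyde. It sets out from 4 and 9:
- Reduction of 4 with LiAlH(O-t-Bu)3 in THF at −78 °C would give 3-(benzyloxy)-4,5-dimethoxybenzaldehyde F13.
- Silylation of 9 (Me3SiOTf, Et3N, Et2O, 0 °C) would give the dienol ether {[(3Z)-1-(benzyloxy)-4-ethoxybuta-1,3-dien-2-yl]oxy}trimethylsilane F14.
- Mukaiyama aldol addition of F14 to F13 and ring closure (BF3·OEt2, CH2Cl2, −78 °C; then TFA), the stepwise form of the hetero-Diels–Alder reaction of oxygenated dienes with aldehydes, would give 3-(benzyloxy)-2-[3-(benzyloxy)-4,5-dimethoxyphenyl]-2,3-dihydro-4H-pyran-4-one F15 as a mixture of diastereomers.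
- Dehydrogenation of F15 with DDQ in 1,4-dioxane at 100 °C, as for flavanones, would erase both stereocentres and come back to the route at 12.

**Further compounds**

F1 | step 5 | 3-(benzyloxy)-2-[3-(benzyloxy)-4,5-dimethoxyphenyl]-5-iodo-4H-pyran-4-one | COc1cc(-c2occ(I)c(=O)c2OCc2ccccc2)cc(OCc2ccccc2)c1OC
F2 | step 5 | {5-(benzyloxy)-6-[3-(benzyloxy)-4,5-dimethoxyphenyl]-4-oxo-4H-pyran-3-yl}magnesium chloride | COc1cc(-c2occ([Mg]Cl)c(=O)c2OCc2ccccc2)cc(OCc2ccccc2)c1OC
F3 | step 5 | 3-(benzyloxy)-2-[3-(benzyloxy)-4,5-dimethoxyphenyl]-5-(1-hydroxy-2,3-dimethoxy-4-oxocyclobut-2-en-1-yl)-4H-pyran-4-one (racemic) | COC1=C(OC)C(O)(c2coc(-c3cc(OC)c(OC)c(OCc4ccccc4)c3)c(OCc3ccccc3)c2=O)C1=O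
F4 | step 5 | 3-(benzyloxy)-2-[3-(benzyloxy)-4,5-dimethoxyphenyl]-5,8-dihydroxy-6,7-dimethoxy-4H-chromen-4-one | COc1cc(-c2oc3c(O)c(OC)c(OC)c(O)c3c(=O)c2OCc2ccccc2)cc(OCc2ccccc2)c1OC
F5 | step 6 | (1-methoxyethenyl)lithium | [Li]C(=C)OC
F6 | step 6 | 2,3,4-trimethoxy-4-(1-methoxyethenyl)cyclobut-2-en-1-one (racemic) | COC(=C)C1(OC)C(OC)=C(OC)C1=O
F7 | step 6 | 2,3,4,5-tetramethoxyphenol | COc1cc(O)c(OC)c(OC)c1OC
F8 | step 6 | 2-(benzyloxy)-1-(2-hydroxy-3,4,5,6-tetramethoxyphenyl)ethan-1-iminium chloride | COc1c(OC)c(OC)c(C(=[NH2+])COCc2ccccc2)c(O)c1OC.[Cl-]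
F9 | step 6 | 2-(benzyloxy)-1-(2-hydroxy-3,4,5,6-tetramethoxyphenyl)ethan-1-one | COc1c(OC)c(OC)c(C(=O)COCc2ccccc2)c(O)c1OC
F10 | step 6 | 2-[(benzyloxy)acetyl]-3,4,5,6-tetramethoxyphenyl 3-(benzyloxy)-4,5-dimethoxybenzoate | COc1cc(C(=O)Oc2c(OC)c(OC)c(OC)c(OC)c2C(=O)COCc2ccccc2)cc(OCc2ccccc2)c1OC
F11 | step 6 | 2-(benzyloxy)-1-[3-(benzyloxy)-4,5-dimethoxyphenyl]-3-(2-hydroxy-3,4,5,6-tetramethoxyphenyl)propane-1,3-dione (racemic) | COc1cc(C(=O)C(OCc2ccccc2)C(=O)c2c(O)c(OC)c(OC)c(OC)c2OC)cc(OCc2ccccc2)c1OC
F12 | step 6 | 3-(benzyloxy)-2-[3-(benzyloxy)-4,5-dimethoxyphenyl]-5,6,7,8-tetramethoxy-4H-chromen-4-one | COc1cc(-c2oc3c(OC)c(OC)c(OC)c(OC)c3c(=O)c2OCc2ccccc2)cc(OCc2ccccc2)c1OC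
F13 | step 4 | 3-(benzyloxy)-4,5-dimethoxybenzaldehyde | COc1cc(C=O)cc(OCc2ccccc2)c1OC
F14 | step 4 | {[(3Z)-1-(benzyloxy)-4-ethoxybuta-1,3-dien-2-yl]oxy}trimethylsilane | CCO/C=C\C(O[Si](C)(C)C)=COCc1ccccc1
F15 | step 4 | 3-(benzyloxy)-2-[3-(benzyloxy)-4,5-dimethoxyphenyl]-2,3-dihydro-4H-pyran-4-one (mixture of diastereomers) | COc1cc(C2OC=CC(=O)C2OCc2ccccc2)cc(OCc2ccccc2)c1OC
A1 | direct plan | 2,3,4,5,6-pentamethoxybenzaldehyde | COc1c(OC)c(OC)c(C=O)c(OC)c1OC
A2 | direct plan | 3-[3-(benzyloxy)-4,5-dimethoxyphenyl]-1-(2,3,4,5,6-pentamethoxyphenyl)prop-2-yn-1-one | COc1c(OC)c(OC)c(C(=O)C#Cc2cc(OC)c(OC)c(OCc3ccccc3)c2)c(OC)c1OC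
A3 | direct plan | 2-[3-(benzyloxy)-4,5-dimethoxyphenyl]-3-iodo-5,6,7,8-tetramethoxy-4H-chromen-4-one | COc1cc(-c2oc3c(OC)c(OC)c(OC)c(OC)c3c(=O)c2I)cc(OCc2ccccc2)c1OC
A4 | direct plan | 2-[3-(benzyloxy)-4,5-dimethoxyphenyl]-3-hydroxy-5,6,7,8-tetramethoxy-4H-chromen-4-one | COc1cc(-c2oc3c(OC)c(OC)c(OC)c(OC)c3c(=O)c2O)cc(OCc2ccccc2)c1OC
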